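The isoflavan is cut at C3–C1' and C4–C4a. The feature used is the C3–C4 ethylene unit that links ring B (through C1') to ring A (through C4a) and carries only C2 as a further branch on C3: a vinylboronate supplies exactly these two carbons, with boron marking the place of C2. One palladium-catalysed enantioselective conjunctive coupling unites a ring B aryllithium, pinacol vinylboronate and a ring A aryl triflate, creating both bonds and the C3 stereocentre. Its precursor is a halide-free lithium aryl(vinyl)boronate complex, made by MOM-directed ortho-lithiation, plus an ortho-benzyloxy aryl triflate. Homologation, oxidation, Mitsunobu closure of O1–C2 and phenol oxidation of ring B finish the quinone.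

Key step: step 5

Numbering: isoflavan numbering is used (O1, C2, C3, C4, C4a, C5–C8, C8a; ring A is the benzo ring, ring C the pyran ring, ring B carries C1'–C6'). The target has the S configuration at C3.

Assumption: the (Rp,Rp) antipode of MandyPhos (C52H50FeN2P2) is written for step 5 on the expectation, by analogy with simple aryl migrations, that it gives the (S)-boronate. If oxidation of an aliquot shows the opposite sense, the (Sp,Sp) antipode, also commercial, is used with no other change.

Design remarks: the ring B aryllithium is made by deprotonation, not by halogen–lithium exchange, so no lithium halide enters the coupling and no bromination step is needed. Benzyl on O1 and MOM on the C2' oxygen are orthogonal, so only the ring A phenol is free at the ring closure. The free C2' phenol at the end lets a mild iodine oxidant act on ring B alone.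

Step 1
Reactants: 1 2,3,4-trimethoxyphenol
Product: 2 1,2,3-trimethoxy-4-(methoxymethoxy)benzene
Conditions: NaH, THF, 0 °C; MOMCl, 0 °C → rt
Reagents that add atoms: chloromethyl methyl ether (MOMCl), COCCl
Why: Williamson-type O-alkylation of the sodium phenoxide by the α-chloro ether should be fast and clean, and the resulting MOM acetal both withstands organolithiums and later directs lithiation to the adjacent C–H (future C1').

Step 2
Reactants: 3 2-hydroxy-4,5-dimethoxybenzaldehyde
Product: 4 2-(benzyloxy)-4,5-dimethoxybenzaldehyde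
Conditions: BnBr, K2CO3, DMF, rt
Reagents that add atoms: benzyl bromide, BrCc1ccccc1
Why: Williamson ether synthesis on the acidic salicylaldehyde phenol with a benzylic bromide in a polar aprotic solvent is routine.

Step 3
Reactants: 4 2-(benzyloxy)-4,5-dimethoxybenzaldehyde
Product: 6 2-(benzyloxy)-4,5-dimethoxyphenol, via aryl formate 5 (not isolated)
Conditions: mCPBA, CH2Cl2, 0 °C → rt; then K2CO3 (cat.), MeOH, rt
Reagents that add atoms: meta-chloroperoxybenzoic acid (mCPBA), OOC(=O)c1cccc(Cl)c1
Why: Baeyer–Villiger (Dakin-type) oxidation, in which the electron-rich trialkoxyaryl group migrates in preference to hydrogen in the Criegee adduct to give the aryl formate, which base-catalysed methanolysis cleaves to the phenol without touching the benzyl ether.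

Step 4
Reactants: 6 2-(benzyloxy)-4,5-dimethoxyphenol
Product: 7 2-(benzyloxy)-4,5-dimethoxyphenyl trifluoromethanesulfonate
Conditions: Tf2O, pyridine, CH2Cl2, 0 °C
Reagents that add atoms: trifluoromethanesulfonic anhydride, O=S(=O)(OS(=O)(=O)C(F)(F)F)C(F)(F)F
Why: O-sulfonylation of the phenol with triflic anhydride and pyridine gives a halide-free aryl triflate, the electrophile class best suited to conjunctive coupling.

Step 5
Reactants: 2 1,2,3-trimethoxy-4-(methoxymethoxy)benzene; 8 pinacol vinylboronate (4,4,5,5-tetramethyl-2-vinyl-1,3,2-dioxaborolane); 7 2-(benzyloxy)-4,5-dimethoxyphenyl trifluoromethanesulfonate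
Product: 11 pinacol {(1S)-2-[2-(benzyloxy)-4,5-dimethoxyphenyl]-1-[2-(methoxymethoxy)-3,4,5-trimethoxyphenyl]ethyl}boronate, via aryllithium 9 (not isolated), via lithium vinylboronate complex 10 (not isolated)
Conditions: 2 (1.05 equiv), n-BuLi (1.0 equiv), THF, 0 °C; 8, −78 °C → rt; Pd(OAc)2 (2 mol %), (Rp,Rp)-MandyPhos C52H50FeN2P2 [1,1'-bis(α-dimethylaminobenzyl)-2,2'-bis(diphenylphosphino)ferrocene] (2.4 mol %), 7, THF, 60 °C
Reagents that add atoms: none
Why: Triflate 7 adds oxidatively to zerovalent palladium (formed from Pd(OAc)2 and the diphosphine), and the cationic arylpalladium binds the vinyl group of complex 10. The ring B aryl then shifts from boron to the α-carbon (C3) anti to palladium while palladium bonds the β-carbon (C4), and reductive elimination forms C4–C4a, so C3–C1' and C4–C4a arise in one catalytic cycle and no ring is closed. The closest known reaction type is the palladium/MandyPhos-catalysed enantioselective conjunctive cross-coupling of aryl(vinyl)boronate complexes with aryl triflates. The new stereocentre C3 is controlled by the chiral diphosphine, which selects the enantioface of the bound vinylboronate during the metallate shift. The step needs the metallate shift to outrun direct transmetallation (Suzuki-type coupling), which is secured by the weakly coordinating triflate counter-ion and a halide-free medium, since 9 is made by deprotonation with a slight deficit of n-BuLi so that neither lithium halide nor a butylboronate complex is present. The lithiation is expected at the C–H next to the OMOM group and not next to OMe, because the chelating acetal is the stronger ortho-director.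

Step 6
Reactants: 11 pinacol {(1S)-2-[2-(benzyloxy)-4,5-dimethoxyphenyl]-1-[2-(methoxymethoxy)-3,4,5-trimethoxyphenyl]ethyl}boronate
Product: 14 (2S)-3-[2-(benzyloxy)-4,5-dimethoxyphenyl]-2-[2-(methoxymethoxy)-3,4,5-trimethoxyphenyl]propan-1-ol, via chloromethyl boronate complex 12 (not isolated), via homologated boronate 13 (not isolated)
Conditions: BrCH2Cl, n-BuLi (added to 11 and BrCH2Cl), THF, −78 °C → rt; then NaOH, H2O2, THF/H2O, 0 °C → rt
Reagents that add atoms: chloromethyllithium (formed in the flask from bromochloromethane, ClCBr, and n-BuLi), [Li]CCl; hydrogen peroxide, OO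
Why: Matteson homologation, in which chloromethyllithium generated by fast bromine–lithium exchange adds to boron and C3 migrates from boron to the CH2 carbon with loss of chloride and retention at C3, after which alkaline peroxide oxidises the now primary C–B bond to the alcohol without touching C3.

Step 7
Reactants: 14 (2S)-3-[2-(benzyloxy)-4,5-dimethoxyphenyl]-2-[2-(methoxymethoxy)-3,4,5-trimethoxyphenyl]propan-1-ol
Product: 15 2-{(2S)-3-hydroxy-2-[2-(methoxymethoxy)-3,4,5-trimethoxyphenyl]propyl}-4,5-dimethoxyphenol
Conditions: H2 (1 atm), 10 % Pd/C, EtOAc/EtOH, rt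
Reagents that add atoms: none
Why: Catalytic hydrogenolysis of the benzyl aryl ether should be clean, since the MOM acetal, the methyl ethers and the stereocentre (which bears no benzylic heteroatom) are inert under neutral conditions.

Step 8
Reactants: 15 2-{(2S)-3-hydroxy-2-[2-(methoxymethoxy)-3,4,5-trimethoxyphenyl]propyl}-4,5-dimethoxyphenol
Product: 16 (3S)-6,7-dimethoxy-3-[2-(methoxymethoxy)-3,4,5-trimethoxyphenyl]-3,4-dihydro-2H-chromene
Conditions: PPh3, DIAD, THF, 0 °C → rt
Reagents that add atoms: none
Why: Intramolecular Mitsunobu etherification, in which the primary alcohol is activated as its alkoxyphosphonium ion and displaced by the only free phenol (O1 on C8a) in a 6-exo-tet SN2 closure at C2 that forms ring C without involving C3, the ring B oxygen being still masked so that no five-membered ether can form.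

Step 9
Reactants: 16 (3S)-6,7-dimethoxy-3-[2-(methoxymethoxy)-3,4,5-trimethoxyphenyl]-3,4-dihydro-2H-chromene
Product: 17 6-[(3S)-6,7-dimethoxy-3,4-dihydro-2H-chromen-3-yl]-2,3,4-trimethoxyphenol
Conditions: HCl (cat.), MeOH, 40 °C
Reagents that add atoms: none
Why: Acid-catalysed acetal exchange with methanol removes the MOM group, while the aryl methyl ethers, the chroman ether and C3 are stable to dilute acid.

Step 10
Reactants: 17 6-[(3S)-6,7-dimethoxy-3,4-dihydro-2H-chromen-3-yl]-2,3,4-trimethoxyphenol
Product: 18 5-[(3S)-6,7-dimethoxy-3,4-dihydro-2H-chromen-3-yl]-2,3-dimethoxycyclohexa-2,5-diene-1,4-dione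
Conditions: PhI(OAc)2, MeCN/H2O (2:1), 0 °C
Reagents that add atoms: water, O
Why: Hypervalent-iodine oxidation of a para-methoxyphenol, in which ligand exchange at trivalent iodine activates the free ring B phenol, water adds at C5' para to the phenolic oxygen and methanol is expelled to give the 2',5'-quinone, while ring A, having no free hydroxyl, is not engaged.

Compound list
1 | 2,3,4-trimethoxyphenol | COc1ccc(O)c(OC)c1OC | starting material
2 | 1,2,3-trimethoxy-4-(methoxymethoxy)benzene | COCOc1ccc(OC)c(OC)c1OC | intermediate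
3 | 2-hydroxy-4,5-dimethoxybenzaldehyde | COc1cc(O)c(C=O)cc1OC | starting material
4 | 2-(benzyloxy)-4,5-dimethoxybenzaldehyde | COc1cc(OCc2ccccc2)c(C=O)cc1OC | intermediate
5 | 2-(benzyloxy)-4,5-dimethoxyphenyl formate | COc1cc(OCc2ccccc2)c(OC=O)cc1OC | intermediate
6 | 2-(benzyloxy)-4,5-dimethoxyphenol | COc1cc(OCc2ccccc2)c(O)cc1OC | intermediate
7 | 2-(benzyloxy)-4,5-dimethoxyphenyl trifluoromethanesulfonate | COc1cc(OCc2ccccc2)c(OS(=O)(=O)C(F)(F)F)cc1OC | intermediate
8 | pinacol vinylboronate (4,4,5,5-tetramethyl-2-vinyl-1,3,2-dioxaborolane) | C=CB1OC(C)(C)C(C)(C)O1 | starting material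
9 | [2-(methoxymethoxy)-3,4,5-trimethoxyphenyl]lithium | [Li]c1cc(OC)c(OC)c(OC)c1OCOC | intermediate
10 | lithium [2-(methoxymethoxy)-3,4,5-trimethoxyphenyl](vinyl)(pinacolato)borate | [Li+].C=C[B-]1(c2cc(OC)c(OC)c(OC)c2OCOC)OC(C)(C)C(C)(C)O1 | intermediate
11 | pinacol {(1S)-2-[2-(benzyloxy)-4,5-dimethoxyphenyl]-1-[2-(methoxymethoxy)-3,4,5-trimethoxyphenyl]ethyl}boronate | COc1cc([C@H](Cc2cc(OC)c(OC)cc2OCc2ccccc2)B2OC(C)(C)C(C)(C)O2)c(OCOC)c(OC)c1OC | intermediate
12 | lithium (chloromethyl){(1S)-2-[2-(benzyloxy)-4,5-dimethoxyphenyl]-1-[2-(methoxymethoxy)-3,4,5-trimethoxyphenyl]ethyl}(pinacolato)borate | [Li+].COc1cc([C@H](Cc2cc(OC)c(OC)cc2OCc2ccccc2)[B-]2(CCl)OC(C)(C)C(C)(C)O2)c(OCOC)c(OC)c1OC | intermediate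
13 | pinacol {(2S)-3-[2-(benzyloxy)-4,5-dimethoxyphenyl]-2-[2-(methoxymethoxy)-3,4,5-trimethoxyphenyl]propyl}boronate | COc1cc([C@H](Cc2cc(OC)c(OC)cc2OCc2ccccc2)CB2OC(C)(C)C(C)(C)O2)c(OCOC)c(OC)c1OC | intermediate
14 | (2S)-3-[2-(benzyloxy)-4,5-dimethoxyphenyl]-2-[2-(methoxymethoxy)-3,4,5-trimethoxyphenyl]propan-1-ol | COc1cc([C@H](Cc2cc(OC)c(OC)cc2OCc2ccccc2)CO)c(OCOC)c(OC)c1OC | intermediate
15 | 2-{(2S)-3-hydroxy-2-[2-(methoxymethoxy)-3,4,5-trimethoxyphenyl]propyl}-4,5-dimethoxyphenol | COc1cc([C@H](Cc2cc(OC)c(OC)cc2O)CO)c(OCOC)c(OC)c1OC | intermediate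
16 | (3S)-6,7-dimethoxy-3-[2-(methoxymethoxy)-3,4,5-trimethoxyphenyl]-3,4-dihydro-2H-chromene | COc1cc([C@H]2COc3cc(OC)c(OC)cc3C2)c(OCOC)c(OC)c1OC | intermediate
17 | 6-[(3S)-6,7-dimethoxy-3,4-dihydro-2H-chromen-3-yl]-2,3,4-trimethoxyphenol | COc1cc([C@H]2COc3cc(OC)c(OC)cc3C2)c(O)c(OC)c1OC | intermediate
18 | 5-[(3S)-6,7-dimethoxy-3,4-dihydro-2H-chromen-3-yl]-2,3-dimethoxycyclohexa-2,5-diene-1,4-dione | COC1=C(OC)C(=O)C([C@H]2COc3cc(OC)c(OC)cc3C2)=CC1=O | target

Total step count: 10.
Longest linear sequence: 9 steps (steps 2, 3, 4, 5, 6, 7, 8, 9 and 10, from 3). The ring B branch (steps 1 and 5 to 10) is 7 steps.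

Steps most likely to fail

Step 5. The aryl or vinyl group may pass directly from boron to palladium (Suzuki-type coupling) instead of undergoing the metallate shift. Oxidative addition of the very electron-rich, ortho-alkoxy triflate may be slow. Enantioface selection may erode with an ortho-substituted migrating aryl. Incomplete lithiation may leave n-BuLi that enters as a butylboronate complex. The fallback forms C3–C4 by auxiliary-controlled enolate alkylation instead; it sets out from 2 and 4 and comes back at 14, so that steps 3 to 6 are bypassed. Compound 2 would be ortho-lithiated (n-BuLi, THF, 0 °C) and the aryllithium opened with ethylene oxide to give 2-[2-(methoxymethoxy)-3,4,5-trimethoxyphenyl]ethanol F1. Oxidation with TEMPO and PhI(OAc)2 in MeCN/H2O would give [2-(methoxymethoxy)-3,4,5-trimethoxyphenyl]acetic acid F2. Activation as the mixed pivalic anhydride (PivCl, Et3N, THF) and reaction with lithiated (S)-4-benzyloxazolidin-2-one would give (4S)-4-benzyl-3-{[2-(methoxymethoxy)-3,4,5-trimethoxyphenyl]acetyl}oxazolidin-2-one F3. In parallel, aldehyde 4 would be reduced (NaBH4, MeOH, 0 °C) to [2-(benzyloxy)-4,5-dimethoxyphenyl]methanol F4 and converted by an Appel reaction (CBr4, PPh3, CH2Cl2, 0 °C) into 1-(benzyloxy)-2-(bromomethyl)-4,5-dimethoxybenzene F5, to be used at once. The chelated sodium Z-enolate of F3 (NaN(SiMe3)2, THF, −78 °C) should be alkylated by F5 on the face away from the benzyl group of the auxiliary. This is expected to give (4S)-4-benzyl-3-{(2S)-3-[2-(benzyloxy)-4,5-dimethoxyphenyl]-2-[2-(methoxymethoxy)-3,4,5-trimethoxyphenyl]propanoyl}oxazolidin-2-one F6. Reductive removal of the auxiliary (LiBH4, THF/H2O, 0 °C) would release alcohol 14.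

Step 6. The thermally fragile carbenoid may decompose before it complexes the hindered secondary benzylic boron, so that unchanged 11 is later oxidised to the C3 carbinol, or more than one CH2 may be inserted. The fallback attaches a two-carbon unit that is then cut back to one; it sets out from 11 and comes back at 14. A Zweifel olefination (CH2=CHMgBr, THF/DMSO, rt; then I2, MeOH, −78 °C; NaOMe, → rt) uses a nucleophile that is stable at room temperature, so complexation of the boron can be driven to completion. It should give, with retention at C3, 1-(benzyloxy)-4,5-dimethoxy-2-{(2R)-2-[2-(methoxymethoxy)-3,4,5-trimethoxyphenyl]but-3-en-1-yl}benzene F7 (same spatial arrangement, descriptor changed by priority only). Ozonolysis with one equivalent of ozone from a titrated CH2Cl2 solution (CH2Cl2/MeOH, −78 °C), quenched directly with NaBH4 so that the epimerisable α-aryl aldehyde is reduced as it forms, would give 14.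

Step 10. Water may add at C3' instead of C5', giving an ortho-quinone, or the sensitive quinone and the electron-rich ring A may be oxidised further in the aqueous medium. The fallback separates oxidation from unmasking; it sets out from 17 and comes back at 18. Oxidation with PhI(OAc)2 in anhydrous MeOH at 0 °C should trap the para position as the isolable quinone monoketal 6-[(3S)-6,7-dimethoxy-3,4-dihydro-2H-chromen-3-yl]-2,3,4,4-tetramethoxycyclohexa-2,5-dien-1-one F8. Mild hydrolysis (aqueous oxalic acid, THF, rt) would then release 18.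

Further compounds
F1 | step 5 | 2-[2-(methoxymethoxy)-3,4,5-trimethoxyphenyl]ethanol | COCOc1c(CCO)cc(OC)c(OC)c1OC
F2 | step 5 | [2-(methoxymethoxy)-3,4,5-trimethoxyphenyl]acetic acid | COCOc1c(CC(=O)O)cc(OC)c(OC)c1OC
F3 | step 5 | (4S)-4-benzyl-3-{[2-(methoxymethoxy)-3,4,5-trimethoxyphenyl]acetyl}oxazolidin-2-one | COCOc1c(CC(=O)N2[C@@H](Cc3ccccc3)COC2=O)cc(OC)c(OC)c1OC
F4 | step 5 | [2-(benzyloxy)-4,5-dimethoxyphenyl]methanol | COc1cc(OCc2ccccc2)c(CO)cc1OC
F5 | step 5 | 1-(benzyloxy)-2-(bromomethyl)-4,5-dimethoxybenzene | COc1cc(OCc2ccccc2)c(CBr)cc1OC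
F6 | step 5 | (4S)-4-benzyl-3-{(2S)-3-[2-(benzyloxy)-4,5-dimethoxyphenyl]-2-[2-(methoxymethoxy)-3,4,5-trimethoxyphenyl]propanoyl}oxazolidin-2-one | COc1cc([C@H](Cc2cc(OC)c(OC)cc2OCc2ccccc2)C(=O)N2[C@@H](Cc3ccccc3)COC2=O)c(OCOC)c(OC)c1OC
F7 | step 6 | 1-(benzyloxy)-4,5-dimethoxy-2-{(2R)-2-[2-(methoxymethoxy)-3,4,5-trimethoxyphenyl]but-3-en-1-yl}benzene | COc1cc([C@H](Cc2cc(OC)c(OC)cc2OCc2ccccc2)C=C)c(OCOC)c(OC)c1OC
F8 | step 10 | 6-[(3S)-6,7-dimethoxy-3,4-dihydro-2H-chromen-3-yl]-2,3,4,4-tetramethoxycyclohexa-2,5-dien-1-one | COC1=C(OC)C(OC)(OC)C=C([C@H]2COc3cc(OC)c(OC)cc3C2)C1=O
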